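The data stem from a simulated flask on assumed constants; the scatter is artificial.

The partner and the temperature change together between the dusk and the midnight run, so a comparison of the two runs cannot separate them. Three flasks with more partner than either run are now to be reckoned.

common to all: substrate 0.050 M; free catalyst 1 mol%
- dusk: partner 1.2 equiv; temperature 26 °C; run made earlier
- midnight: partner 1.9 equiv; temperature 40 °C; run made earlier
- ochre: partner 2.50 equiv; temperature 20 °C; time 6.0 min
- red: partner 2.50 equiv; temperature 45 °C; time 6.0 min
- violet: partner 2.50 equiv; at 20 °C until 80 s, from then on at 45 °C; time 6.0 min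

- dusk (time / min: product / %, substrate / %): 0.833: 4.6, 94.8; 2.00: 11.0, 88.8; 4.00: 20.3, 78.8; 6.00: 28.9, 71.3
- midnight (time / s: product / %, substrate / %): 12.0: 2.9, 96.6; 20.0: 4.4, 95.0; 60.0: 13.4, 85.7; 120: 25.0, 75.0

(readings scatter by 0.3 percentage points)

* the best flask by amount of product, in percent of the substrate charged; "all alike" if 1.5 percentage points covers them all (ochre / red / violet / all alike)
* amount of product at the end, in percent of the substrate charged, ochre
* amount of product at the end, in percent of the substrate charged, red
* amount of product at the end, in percent of the substrate charged, violet

In both runs product and substrate add up to between 99.1% and 100% of the charge, so each reading gives a slope, the pseudo-first-order constant: the logarithm of the inverse substrate fraction over time. The last readings give 0.0564 min⁻¹ for dusk and 0.144 min⁻¹ for midnight. Read at each time, the dusk slope sinks from 0.0641 min⁻¹ at the first reading to 0.0564 min⁻¹ at the last, while the partner in that run falls, so this reckoning takes the rate as proportional to partner, with one partner used per product.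

Divided by the mean partner of each run, the slopes become 0.0534 min⁻¹ and 0.0810 min⁻¹ per equivalent. A constant factor per degree then carries them to the new temperatures. At 2.50 equiv, ochre starts at a slope of 0.112 min⁻¹ and red at 0.235 min⁻¹, which is 2.10 times faster. Violet has ochre's slope until 80 s and red's afterwards.

Violet therefore reaches 1.25 as its unslowed exponent, the starting slope summed over the time spent at each temperature. Ochre reaches 0.670 and red 1.41. Falling substrate is already contained in the exponential, since the fraction left is exp(−exponent). Falling partner is the further slowing: its mean lies below the charge by half the conversion, which multiplies the exponent by 0.902 for ochre, 0.849 for red and 0.858 for violet. The reckoned product is then 45.4% in ochre, 69.8% in red and 65.7% in violet. Red leads violet by 4.1 percentage points, more than the margin of 1.5 points.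

The forecast, for which “the rate looks first order in substrate and about zero order in partner”, names red and gives 20.1% for ochre, 69.3% for red and 62.1% for violet, lower than this reckoning at ochre. The flasks end at 36.6% in ochre, 69.2% in red and 63.8% in violet, and the best is red.

    substrate + free catalyst ⇌ catalyst intermediate A (K = 17.9 M⁻¹, k = 725 M⁻¹ min⁻¹, Ea = 52.0 kJ mol⁻¹, ΔH = −34.0 kJ mol⁻¹)
    partner + catalyst intermediate A ⇌ catalyst intermediate B (K = 6.70 M⁻¹, k = 328 M⁻¹ min⁻¹, Ea = 44.0 kJ mol⁻¹, ΔH = −16.0 kJ mol⁻¹)
    catalyst intermediate B ⇌ by-product + catalyst intermediate C (K = 0.540 M, k = 90.4 min⁻¹, Ea = 69.0 kJ mol⁻¹, ΔH = −47.0 kJ mol⁻¹)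
    catalyst intermediate C → free catalyst + product (k = 53.6 min⁻¹, Ea = 63.0 kJ mol⁻¹)
    (constants at 20 °C)

Ochre reads 8.8 points below its reckoned value, while violet reads 63.8% against 65.7%. Taking the rate as proportional to the free catalyst charged, the exponent of violet scales to a neighbouring flask with 0.25 mol% of free catalyst, a quarter of the charge. Its unslowed exponent is 0.312, its partner factor 0.946, and its reckoned product 25.6%. That flask ends with 76% of its substrate unbound and 24.0% of product.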